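Readings and results were generated by integration for an exercise, and the scatter is random.

The flask is to be stopped by what is left of right-handed substrate, not by the clock.

all flasks: impurity 0.96 mM
- Sunday's: left-handed substrate 0.025 M; right-handed substrate 0.025 M; reagent 0.15 M; free catalyst 7 mM; run made earlier
- Wednesday's: left-handed substrate 0.038 M; right-handed substrate 0.038 M; reagent 0.15 M; free catalyst 7 mM; run made earlier
- flask: left-handed substrate 0.050 M; right-handed substrate 0.050 M; reagent 0.150 M; free catalyst 7.0 mM; time 20 h

| run | time / h | right-handed substrate / % | left-handed substrate / % | left-handed product / % |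
|---|---|---|---|---|
| Sunday's | 0.667 | 48.2 | 13.7 | 36.2 |
| Sunday's | 2.00 | 48.2 | 1.3 | 48.5 |
| Sunday's | 3.00 | 46.5 | 0.1 | 49.8 |
| Sunday's | 5.00 | 45.0 | 1.0 | 49.2 |
| Sunday's | 8.00 | 44.1 | 0.7 | 50.0 |
| Sunday's | 10.0 | 40.9 | 0 | 49.3 |
| Sunday's | 12.0 | 40.1 | 0 | 50.3 |
| Wednesday's | 0.667 | 48.8 | 15.3 | 35.7 |
| Wednesday's | 2.00 | 47.2 | 1.7 | 47.9 |
| Wednesday's | 3.00 | 46.6 | 0 | 49.1 |
| Wednesday's | 5.00 | 45.1 | 0 | 50.4 |
| Wednesday's | 8.00 | 43.6 | 0 | 49.8 |
| Wednesday's | 10.0 | 42.7 | 0 | 50.6 |
| Wednesday's | 12.0 | 41.8 | 0.2 | 49.8 |

(each reading ± 0.5 percentage points)

- free catalyst is single-handed; left-handed substrate and right-handed substrate are mirror images of each other, charged as a racemate, each of them at the stated concentration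
- the numbers in the tables scatter by 0.5 percentage points (one standard deviation)
- candidate steps: reagent + free catalyst + left-handed substrate -> free catalyst + left-handed product; reagent + free catalyst + right-handed substrate -> free catalyst + right-handed product; free catalyst + impurity -> spent catalyst A; free catalyst -> spent catalyst B; 2 free catalyst <-> resting dimer

- whether the excess of right-handed substrate over left-handed substrate among what is left of the two reaches 99 % by 20 h (yes / no)
- the highest excess of right-handed substrate over left-handed substrate among what is left of the two up to 20 h

Take x and y as the fractions left of left-handed and right-handed substrate, each of its own charge. Both candidate steps carry the same [reagent] and [free catalyst], and each is first-order in its own substrate. Dividing one rate by the other therefore cancels them, and ln x / ln y stays constant. At 2.00 h, Sunday's run reads 99.5 and Wednesday's 58.7, so the scatter is wide. Their mean, 79.1, is the value read here for the selectivity factor.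

Now the settings. By hand, substrate load should cancel, and Wednesday's run, with 1.52 times Sunday's charge, reads 47.2 % of right-handed substrate at 2.00 h against Sunday's 48.2 %. Reagent, catalyst and impurity were the same in both runs, so the readings do not test them. By hand they change the clock for both substrates together and leave the factor unchanged. In the flask, the left-handed substrate's charge equals a third of the reagent charge.

The wanted excess means x/y = 0.00503. Since x = y^s, where s is the factor, right-handed substrate then stands at 46.7 % of the two charged. Wednesday's run is below that level at 5.00 h, with 45.1 %, and the flask has 4.00 times as long. This reckoning therefore commits to yes, with the excess still climbing as y falls.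

The forecast also says yes, with a highest excess of 100 %: “Nothing listed regenerates left-handed substrate, since no racemisation step is offered, so the excess only climbs”.

The flask gives yes and 100 %.

    reagent + free catalyst + left-handed substrate → free catalyst + left-handed product (k = 2.40 M⁻² s⁻¹)
    reagent + free catalyst + right-handed substrate → free catalyst + right-handed product (k = 0.0290 M⁻² s⁻¹)
    free catalyst + impurity → spent catalyst A (k = 12.0 M⁻¹ s⁻¹)
    free catalyst → spent catalyst B (k = 3.40 × 10⁻⁵ s⁻¹)
    2 free catalyst ⇌ resting dimer, settled at all times (K = 830 M⁻¹)

The flask reaches the wanted excess at 3.71 h, with 46.9 % of right-handed substrate left. At 2.00 h the flask holds 48.1 % of right-handed substrate, which the factor turns into 2.53 % of left-handed substrate, against 2.20 % standing there. On Sunday's run, the 46.5 % of right-handed substrate at 3.00 h gives 0.161 % by the same factor, and the left-handed substrate there reads 0.1 %.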